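## Structural features

The target is a briarane. A cyclohexane ring A (C1, C14, C13, C12, C11, C10) is trans-fused along C1–C10 to a ten-membered carbocycle (C1 to C10), and a γ-lactone (C7, C8, C17, C19 and the ring oxygen) is fused to that ring at C7–C8. There are eleven stereocentres: C6, C7, C8, C9, C10, C11 and C12 form an unbroken row, C17 branches from C8, and the quaternary C1 (methyl C15) links the row to C2 and C14. Ring A carries an axial acetate at C14, an axial isovalerate at C12 and a spiro-epoxide at C11 (C20), with the epoxide oxygen on the face of the C12 and C14 oxygens. The large ring carries an isobutyrate at C2, a secondary allylic chloride at C6 beside the exocyclic C5=C16 methylene, a tertiary alcohol at C8 and an acetate at C9. The fragile points are the acid-labile 1,1-disubstituted epoxide, the allylic chloride, the β-hydroxy lactone (retro-aldol, elimination) and five oxygens that must end with four different substituents. The real difficulty is closing the ten-membered ring in the presence of all this, together with the C8/C9 pair, whose oxygens are trans-diaxial on a six-membered template. The key step exploits the C3–C4 bond: it is the only CH2–CH2 unit of the ten-membered ring and sits between the oxygenated C2 (origin of an enol ether radical cation) and the C5=C16 methylene (what an allylsilane leaves behind after attacking an electrophile).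

## Logic of the disconnections

43 to 40: the O2 isobutyrate and the O8–H bond are cut and the C2 carbinol is taken back to a ketone. This removes one stereocentre and leaves a carbonyl where the ring was closed. The forward demand is hydride addition to C2 from the face away from C15 and acylation of a neopentyl alcohol while O8 stays silylated.

40 to 39 to 38: C3–C4 is cut. It is the only unfunctionalised bond of the ring and both neighbours (C2 oxygen, C5=C16) are the natural residues of an enol ether and an allylsilane. The gain is an open chain held by ring A and the lactone. The forward step must form the C–C bond faster than solvent captures the radical cation.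

38 to 36: the O–CH3 bond of the enol ether is cut, because the enol ether is too labile to carry; 36 is a robust methyl ketone. The forward step must enolise the ketone selectively and alkylate on oxygen with four ester carbonyls present.

36 to 30 and 33: C6–C7 and the lactone bond C19–O7 are cut. A carbinol beside an allylic chloride is the retron of a γ-chloroallyl addition to an aldehyde, and the lactone closes once O7 exists. This removes C4, C5, C6, C16 and two stereocentres. The demand is anti C6/C7 and the correct aldehyde face. 33 comes from 31 by allylic chlorination.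

30 to 29: C2 and C7 are reconnected as a C2=C7 alkene, which turns the seco chain into ring B of a trans-decalin. The gain is a rigid template that fixes C8, C9 and C10. The demand is that C2=C7 is the only alkene at the time of cleavage.

29 to 24: the O8 silyl ether and the O9/O14 acetates are removed and C9 is inverted through its ketone (25). The trans-diaxial C8/C9 diol is thus reduced to a cis-diol that a carbonyl addition can deliver. The demand is hydride delivery to C9 from the face away from C15.

24 to 21 and 22: C8–C17 is cut (aldol). This removes C17, C18, C19 and two stereocentres. The demand is attack on the β face of the C8 ketone.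

21 to 19 to 18: the C9–O bond (α′-hydroxylation) and the C8 carbonyl (allylic oxidation) are removed. Ring B is then a plain methylcyclohexene.

18 to 17 to 16 to 14 to 13 to 10 and 11: in ring A the C12 ester, the epoxide (from the allylic alcohol), the C11=C20 alkene (from an amine oxide), the C12 carbinol (from a ketone) and finally the C11–C20 bond and the C10–H bond are cut. The last two go back to an enone by reductive aminomethylation.

10 to 9 to 7 to 5: the C14–O bond is cut to a conjugate borylation of a cross-conjugated dienone, and C13=C14 to a dehydrogenation.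

5 to 4 to 1 and 2: C2=C3 is cut (Wittig on the saturated ketone of 1) after the alkene is moved back to the exocyclic position.

## Other disconnections considered

Alternative 1: The cut is in ring A at C1–C14 and C10–C11. The forward key step is a thermal Diels–Alder reaction of an (E)-2-methyl enal carrying C8–C9 as a dioxolane with a 1-benzyloxy-3-silyloxy pentadiene, giving cycloadduct A1.
- In its favour: one step makes two ring bonds, the quaternary C1 and up to three further ring A stereocentres, and C9 comes from the chiral pool. For ring A this is better in step economy than the chosen plan, which spends about ten steps there.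
- Against it here: an α-methyl, β-substituted enal is a sluggish dienophile; endo and facial selectivity rest on one allylic stereocentre; C11 arrives as a methyl-bearing methine that must still become the spiro-epoxide.
- Comparison: structurally it answers ring A, not the medium ring, and a macrocyclisation is still required. Mechanistically a concerted cycloaddition is more predictable than an anodic radical-cation closure. It could feed the same ring closure, so it is a complement rather than a replacement.

Alternative 2: The cut is C1–C10. The forward key step is a transannular Michael addition in a fourteen-membered ring: the enolate of the C2/C14 2-methyl-1,3-dione adds through C1 to C10 of an enal, giving A2.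
- In its favour: a fourteen-membered ring is easier to close than a ten-membered one, and one bond creates ring A, the ten-membered ring and the quaternary C1 together. On ring-forming economy it is better than the chosen plan.
- Against it here: the relative configuration at C1, C10 and C11 depends on the conformation of a flexible macrocycle. The two dione carbonyls must afterwards be told apart and reduced to C2 and C14 carbinols of defined configuration. The (Z)-C5=C6 alkene with its C16 methyl must later become the C6 chloride with exocyclic C5=C16 by an allylic chlorination with transposition. The C11 formyl group must become the epoxide.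
- Comparison: the chosen plan places the chloride, the epoxide and all esters before ring closure and leaves four steps after it; this plan closes early and then has a long, selectivity-laden endgame. Mechanistically a base-mediated conjugate addition is milder than electrolysis but reversible.

Alternative 3: The cut is C4–C5 in the forward sense, with C2–C7 of a decalinol broken. The forward key step is an anionic oxy-Cope rearrangement of a C2 vinyl carbinol bearing a C7 allenyl group, which expands the six-membered ring to the ten-membered C2 ketone A3 with a C16=C5–C6=C7 diene.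
- In its favour: the ring arises by ring expansion, so no high-dilution closure is needed; on that point it is better than the chosen plan. It uses the same disposable C2–C7 decalin bond as the chosen plan and gives the C2 ketone and C5=C16 directly. The reaction class is well established for cyclodecenones.
- Against it here: a vinyl and an allenyl group must be placed cis on C2 and C7 next to the quaternary C8 carbinol. Potassium alkoxide conditions meet silyl ethers and a β-oxygenated carbinol. The conjugated diene must afterwards be converted into C6–Cl and C7–O with control of regiochemistry and of two stereocentres, where 1,4-addition competes. C19 must still be oxidised to the lactone.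
- Comparison: step count to the ring is similar. The ring-forming step is better precedented than the chosen one, but the lactone and chloride are made after ring formation, where the chosen plan has them in place before it.

Key step: step 23

Remarks:
- Briarane numbering is used throughout. In decalin intermediates β is the face of the C15 methyl and α the face of H10.
- The precursor 38 and the product 39 of the key step were compared centre by centre with the target and agree with it, so no structural correction is made.
- 38 keeps its three esters and its O8 silyl ether; the ether is needed to remove the only internal oxygen nucleophile that could reach C3. The design is improved only in the medium, which is made poor in methanol and very dilute.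
- The chemoselective methylenation of the saturated ketone of 1 (step 1) is taken as known behaviour of this diketone.

Step 1
Reactants: 1 (S)-Wieland–Miescher ketone; 2 methyltriphenylphosphonium bromide
Product: 4 C2-methylidene enone, via methylidenetriphenylphosphorane 3 (not isolated)
Conditions: 2, KOt-Bu, THF, 0 °C; then 1, 0 °C to rt
Reagents that add atoms: none
Why: Wittig methylenation; the ylide should take the saturated C2 ketone because the C12 carbonyl is deactivated by conjugation. No stereocentre is touched and C3 is in place.

Step 2
Reactants: 4 C2-methylidene enone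
Product: 5 2-methyl-2(7)-ene enone
Conditions: RhCl3·3H2O (5 mol%), EtOH, 80 °C
Reagents that add atoms: none
Why: Metal-hydride alkene isomerisation moves the exocyclic double bond into the ring; C7 is the only ring neighbour with hydrogens (C1 is quaternary), so a single trisubstituted C2(CH3)=C7 alkene should form. This alkene is the latent cleavage site of ring B.

Step 3
Reactants: 5 2-methyl-2(7)-ene enone
Product: 7 cross-conjugated dienone, via trimethylsilyl dienol ether 6 (not isolated)
Conditions: LiN(i-Pr)2, Me3SiCl, THF, −78 °C; then Pd(OAc)2, MeCN, rt
Reagents that add atoms: none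
Why: Saegusa–Ito oxidation; kinetic deprotonation of the enone occurs at the α′-methylene C13 and divalent palladium dehydrogenates the silyl dienol ether to the C13=C14 enone. The isolated C2=C7 alkene takes no part.

Step 4
Reactants: 7 cross-conjugated dienone
Product: 9 14α-hydroxy enone, via 14α-pinacolboryl enone 8 (not isolated)
Conditions: B2pin2, CuCl (5 mol%), NaOt-Bu, DPEphos, MeOH, THF, rt; then 30% H2O2, pH 7 buffer, 0 °C
Reagents that add atoms: hydrogen peroxide, OO
Why: Copper-catalysed conjugate borylation goes to the less substituted terminus C14 (C10 would become quaternary). The boryl-copper species adds to C14 on the face opposite the C15 methyl of the adjacent quaternary C1, and oxidation with retention gives the axial 14α alcohol.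

Step 5
Reactants: 9 14α-hydroxy enone
Product: 10 14α-silyloxy enone
Conditions: TBSOTf, 2,6-lutidine, CH2Cl2, −78 °C
Reagents that add atoms: tert-butyldimethylsilyl trifluoromethanesulfonate, CC(C)(C)[Si](C)(C)OS(=O)(=O)C(F)(F)F
Why: Silylation of the hindered β-hydroxy ketone without base-induced elimination; the ether survives dissolving metal and later shields the axial approach to C12.

Step 6
Reactants: 10 14α-silyloxy enone; 11 dimethyl(methylidene)ammonium iodide
Product: 13 11-aminomethyl 12-ketone, via trans-fused lithium enolate 12 (not isolated)
Conditions: Li, NH3(l), THF, t-BuOH (1 equiv), −78 °C; NH3 evaporated; 11, THF, −78 to 0 °C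
Reagents that add atoms: none
Why: Birch reduction of the enone protonates C10 axially and gives the trans-fused C11=C12 lithium enolate. This regiodefined enolate is trapped at C11 in a Mannich reaction, which installs C20; the C11 configuration is immaterial because C11 becomes trigonal in step 8.

Step 7
Reactants: 13 11-aminomethyl 12-ketone
Product: 14 12α-hydroxy amine
Conditions: LiBH(s-Bu)3, THF, −78 °C
Reagents that add atoms: none
Why: The bulky borohydride attacks equatorially; the axial path is also blocked by the 1,3-related axial 14α-silyloxy group, so the axial 12α alcohol should form. The low temperature avoids β-elimination of the amine.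

Step 8
Reactants: 14 12α-hydroxy amine
Product: 16 11(20)-en-12α-ol, via amine N-oxide 15 (not isolated)
Conditions: 30% H2O2, MeOH, rt; then PhMe, 100 °C
Reagents that add atoms: none
Why: Cope elimination; hydrogen peroxide oxidises only nitrogen, and the syn elimination can take only the C11 hydrogen, so the exocyclic C11=C20 methylene forms next to the 12α alcohol.

Step 9
Reactants: 16 11(20)-en-12α-ol
Product: 17 11,20-epoxy-12α-ol
Conditions: VO(acac)2 (2 mol%), t-BuOOH, CH2Cl2, 0 °C
Reagents that add atoms: tert-butyl hydroperoxide, CC(C)(C)OO
Why: Hydroxyl-directed epoxidation delivers oxygen syn to the 12α hydroxyl, on the α face that is also remote from the C15 methyl, giving the epoxide with oxygen α and C20 β. The C2=C7 alkene has no directing hydroxyl and is spared.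

Step 10
Reactants: 17 11,20-epoxy-12α-ol
Product: 18 12α-isovalerate
Conditions: isovaleric anhydride, DMAP, Et3N, CH2Cl2, rt
Reagents that add atoms: 3-methylbutanoic anhydride, CC(C)CC(=O)OC(=O)CC(C)C
Why: DMAP-catalysed acylation of the only free hydroxyl; the final O12 ester is placed now because no organometallic reagent that attacks esters follows.

Step 11
Reactants: 18 12α-isovalerate
Product: 19 2(7)-en-8-one
Conditions: Rh2(caprolactamate)4 (1 mol%), t-BuOOH, K2CO3, CH2Cl2, rt
Reagents that add atoms: tert-butyl hydroperoxide, CC(C)(C)OO
Why: Allylic C–H oxidation through an allylic peroxide; C8 is the only ring methylene allylic to C2=C7 (C1 is quaternary), and a secondary C–H reacts before the C3 methyl. The β-methyl enone formed has the C8 carbonyl and keeps C2=C7.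

Step 12
Reactants: 19 2(7)-en-8-one
Product: 21 9α-hydroxy enone, via sodium dienolate 20 (not isolated)
Conditions: NaN(SiMe3)2, THF, −78 °C; then 2-(phenylsulfonyl)-3-phenyloxaziridine
Reagents that add atoms: 2-(phenylsulfonyl)-3-phenyloxaziridine, O=S(=O)(c1ccccc1)N1OC1c1ccccc1
Why: Kinetic α′-enolisation at C9 (the ketone is far more acidic than the ester) followed by electrophilic hydroxylation of the enolate. The oxidant should approach C9 from the α face, away from the 1,3-related C15 methyl, giving the equatorial 9α alcohol, which is inverted in steps 14 and 16.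

Step 13
Reactants: 21 9α-hydroxy enone; 22 N-methoxy-N-methylpropanamide
Product: 24 8α,9α-diol amide, via lithium (Z)-amide enolate 23 (not isolated)
Conditions: 22 (3.2 equiv), LiN(i-Pr)2, THF, −78 °C; then 21, −78 to −40 °C; AcOH quench
Reagents that add atoms: none
Why: Aldol 1,2-addition to the β,β-disubstituted enone. In the lithium chelate of the C8 carbonyl and the 9α alkoxide, ring carbon C10 lies on the α side and H9 on the β side, so the enolate should enter from β (nucleophile trans to the α-oxygen, cis-diol), placing C17 equatorial and the C8 hydroxyl axial α. The (Z)-enolate in a chair transition state with C9 as the larger ketone substituent sets C17 as in the target.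

Step 14
Reactants: 24 8α,9α-diol amide
Product: 25 8α-hydroxy-9-ketone
Conditions: Dess–Martin periodinane, NaHCO3, CH2Cl2, 0 °C to rt
Reagents that add atoms: none
Why: Oxidation of the only secondary alcohol; the tertiary C8 hydroxyl cannot be oxidised and the buffer prevents acid-induced shifts of the α-ketol.

Step 15
Reactants: 25 8α-hydroxy-9-ketone
Product: 26 14α-hydroxy 9-ketone
Conditions: HF·pyridine, pyridine, THF, 0 °C to rt
Reagents that add atoms: none
Why: Fluoride cleavage of the secondary silyl ether under buffered, non-basic conditions, which avoid retro-aldol of the β-hydroxy amide and spare the epoxide. Desilylation is placed here so that O9 and O14 can be acetylated together.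

Step 16
Reactants: 26 14α-hydroxy 9-ketone
Product: 27 8α,9β,14α-triol
Conditions: NaBH4, MeOH/CH2Cl2, −40 °C; AcOH quench
Reagents that add atoms: none
Why: Hydride should attack the C9 ketone along the equatorial α trajectory because the axial β path is blocked by the 1,3-diaxial C15 methyl, giving the axial 9β alcohol trans to the 8α hydroxyl. The N-methoxy-N-methyl amide and the ester are not reduced.

Step 17
Reactants: 27 8α,9β,14α-triol
Product: 28 9β,14α-diacetate
Conditions: Ac2O, DMAP, pyridine, CH2Cl2, rt
Reagents that add atoms: acetic anhydride, CC(=O)OC(C)=O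
Why: Both secondary alcohols are acetylated in one operation and the tertiary allylic C8 hydroxyl is left. Prompt acylation of O9 also removes the hydroxyl that could lactonise onto C19.

Step 18
Reactants: 28 9β,14α-diacetate
Product: 29 8α-triethylsilyl ether
Conditions: TESOTf, 2,6-lutidine, CH2Cl2, −78 to −20 °C
Reagents that add atoms: triethylsilyl trifluoromethanesulfonate, CC[Si](CC)(CC)OS(=O)(=O)C(F)(F)F
Why: Only a silyl triflate silylates the tertiary alcohol; the low temperature and the hindered base protect the epoxide. The ether is needed for the non-chelated aldehyde addition in step 21 and for the electrolysis.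

Step 19
Reactants: 29 8α-triethylsilyl ether
Product: 30 seco keto aldehyde
Conditions: O3, CH2Cl2, −78 °C; then PPh3
Reagents that add atoms: ozone, [O-][O+]=O
Why: Ozonolysis of the only alkene cleaves C2=C7 and opens ring B to the C2 methyl ketone and the C7 aldehyde. The α-carbon of the aldehyde (C8) is quaternary, so it cannot epimerise.

Step 20
Reactants: 31 [2-(chloromethyl)allyl]trimethylsilane
Product: 33 3,3-dichloro-2-(trimethylsilylmethyl)propene, via α-chloroallyllithium 32 (not isolated)
Conditions: LiN(i-Pr)2, THF, −95 °C; then C2Cl6
Reagents that add atoms: hexachloroethane, ClC(Cl)(Cl)C(Cl)(Cl)Cl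
Why: Deprotonation at the CH2Cl group, which is both allylic and α to chlorine, gives an α-chloroallyllithium that is chlorinated by hexachloroethane. A 1,3-dichloride formed by γ-attack would serve equally, because both give the same allylchromium reagent.

Step 21
Reactants: 30 seco keto aldehyde; 33 3,3-dichloro-2-(trimethylsilylmethyl)propene
Product: 36 lactone methyl ketone, via γ-chloroallylchromium dichloride 34 (not isolated), via anti-chlorohydrin amide 35 (not isolated)
Conditions: 33, CrCl2, THF, 0 °C to rt; then PPTS, PhMe, 45 °C
Reagents that add atoms: none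
Why: Nozaki–Hiyama-type addition: divalent chromium converts 33 into a γ-chloroallyl chromium reagent that adds to the aldehyde through a chair transition state with chlorine equatorial, giving the anti (6S,7R) chlorohydrin. The aldehyde face follows the Felkin–Anh model (silyloxy group anti, nucleophile passing the smaller C17 branch, not C9); the methyl ketone does not react. Mild acid then transfers the acyl group from the amide to O7 and closes the γ-lactone.

Step 22
Reactants: 36 lactone methyl ketone
Product: 38 seco methyl enol ether allylsilane, via potassium enolate 37 (not isolated)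
Conditions: KN(SiMe3)2, THF/DMPU, −78 °C; then MeOTf
Reagents that add atoms: methyl trifluoromethanesulfonate, COS(=O)(=O)C(F)(F)F
Why: The methyl ketone has the most acidic and most accessible C–H, so one equivalent of the hindered amide base should enolise it kinetically. The dissociated potassium enolate is alkylated on oxygen by the hard methyl triflate, giving the 2-methoxyalkene (C2–OCH3, C2=C3).

Step 23
Reactants: 38 seco methyl enol ether allylsilane
Product: 39 ten-membered dimethyl ketal
Conditions: reticulated vitreous carbon anode, Pt cathode, undivided cell, 0.1 M LiClO4, MeOH/CH2Cl2 1:4, 2,6-lutidine, 2 mA constant current, 2.2 F/mol, 0.002 M, rt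
Reagents that add atoms: methanol, CO
Why: Proposed new method: anodic oxidation removes one electron from the methyl enol ether, the most electron-rich π system, and the terminal carbon C3 of the radical cation is attacked by C4 of the allylsilane; the β-silyl cation at C5 then loses silicon to methanol to give C5=C16, and the C2 radical is oxidised again and captured by methanol as the dimethyl ketal. The closest known reaction type is the anodic olefin coupling of enol ether radical cations with allylsilanes, which is established for five- to seven-membered rings but not for a ten-membered ring. The ten-membered ring (C1 to C10) closes in an endo mode by head-to-head union of the two chain termini, with ring A and the γ-lactone as rigid turns that hold both arms on the same side. No stereocentre is formed. The step needs chemoselective oxidation of the enol ether (esters, epoxide, alkyl chloride and the chloride-deactivated allylsilane lie at higher potential), bond formation at C4 (directed by the β-effect of silicon) and cyclisation faster than methanol capture. The last is served by high dilution, low current density, a methanol-poor solvent and the O8 silyl ether, which removes the only internal oxygen nucleophile within reach of C3.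

Step 24
Reactants: 39 ten-membered dimethyl ketal
Product: 40 ten-membered C2 ketone
Conditions: PPTS, acetone/H2O 10:1, 40 °C
Reagents that add atoms: water, O
Why: Mild acid hydrolysis of the dimethyl ketal; the weak acid should leave the epoxide, the tertiary silyl ether and the allylic chloride intact.

Step 25
Reactants: 40 ten-membered C2 ketone
Product: 41 (2S)-alcohol
Conditions: NaBH4, CeCl3·7H2O, MeOH, −40 °C
Reagents that add atoms: none
Why: Carbonyl-selective hydride reduction (Luche conditions) that leaves lactone and esters. Hydride should add to C2 from the periphery of the ring on the α face, away from the C15 methyl of the adjacent quaternary C1, placing the hydroxyl on the C15 side as in the target.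

Step 26
Reactants: 41 (2S)-alcohol
Product: 42 2-isobutyrate
Conditions: isobutyric anhydride, DMAP, Et3N, CH2Cl2, rt
Reagents that add atoms: 2-methylpropanoic anhydride, CC(C)C(=O)OC(=O)C(C)C
Why: DMAP-catalysed acylation of the only free hydroxyl; O8 is still silylated, so no selectivity question arises.

Step 27
Reactants: 42 2-isobutyrate
Product: 43 CNP0194902.1
Conditions: HF·pyridine, pyridine, THF, 0 °C to rt
Reagents that add atoms: none
Why: Fluoride cleaves the tertiary triethylsilyl ether; buffering with pyridine protects the epoxide and the allylic chloride and avoids basic conditions under which acyl groups could migrate.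

## Compound list

1 | (S)-Wieland–Miescher ketone | C[C@]12CCC(=O)C=C1CCCC2=O | starting material
2 | methyltriphenylphosphonium bromide | C[P+](c1ccccc1)(c1ccccc1)c1ccccc1.[Br-] | starting material
3 | methylidenetriphenylphosphorane (not isolated) | C=P(c1ccccc1)(c1ccccc1)c1ccccc1 | intermediate
4 | enone with exocyclic C2=C3 methylidene; C10=C11–C12=O; C15 on quaternary C1 | C[C@]12CCC(=O)C=C1CCCC2=C | intermediate
5 | enone with endocyclic C2(CH3)=C7 alkene | C[C@]12CCC(=O)C=C1CCC=C2C | intermediate
6 | 12-trimethylsilyloxy-10,12-diene (silyl dienol ether of 5, not isolated) | C[C@]12CC=C(O[Si](C)(C)C)C=C1CCC=C2C | intermediate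
7 | cross-conjugated 10(11),13(14)-dien-12-one with C2(CH3)=C7 | C[C@]12C=CC(=O)C=C1CCC=C2C | intermediate
8 | 14α-pinacolboryl 10-en-12-one (not isolated) | C[C@]12[C@@H](B3OC(C)(C)C(C)(C)O3)CC(=O)C=C1CCC=C2C | intermediate
9 | 14α-hydroxy 10-en-12-one | C[C@]12[C@@H](O)CC(=O)C=C1CCC=C2C | intermediate
10 | 14α-tert-butyldimethylsilyloxy 10-en-12-one | C[C@]12[C@@H](O[Si](C)(C)C(C)(C)C)CC(=O)C=C1CCC=C2C | intermediate
11 | dimethyl(methylidene)ammonium iodide (Eschenmoser's salt) | C=[N+](C)C.[I-] | starting material
12 | trans-fused lithium 11-en-12-olate, H10 α (not isolated) | C[C@]12[C@@H](O[Si](C)(C)C(C)(C)C)CC(O[Li])=C[C@@H]1CCC=C2C | intermediate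
13 | trans-decalin 12-ketone with equatorial 11-(dimethylaminomethyl) group (C20), H10 α, 14α-OTBS | C[C@]12[C@@H](O[Si](C)(C)C(C)(C)C)CC(=O)[C@@H](CN(C)C)[C@@H]1CCC=C2C | intermediate
14 | 12α (axial) alcohol of 13 | C[C@]12[C@@H](O[Si](C)(C)C(C)(C)C)C[C@@H](O)[C@@H](CN(C)C)[C@@H]1CCC=C2C | intermediate
15 | N-oxide of 14 (not isolated) | C[C@]12[C@@H](O[Si](C)(C)C(C)(C)C)C[C@@H](O)[C@@H](C[N+](C)(C)[O-])[C@@H]1CCC=C2C | intermediate
16 | allylic alcohol: exocyclic C11=C20, 12α-OH, 14α-OTBS, H10 α | C[C@]12[C@@H](O[Si](C)(C)C(C)(C)C)C[C@@H](O)C(=C)[C@@H]1CCC=C2C | intermediate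
17 | 11,20-epoxide (oxygen α, C20 β) with 12α-OH | C[C@]12[C@@H](O[Si](C)(C)C(C)(C)C)C[C@@H](O)[C@]3(CO3)[C@@H]1CCC=C2C | intermediate
18 | 12α-isovalerate of 17 | C[C@]12[C@@H](O[Si](C)(C)C(C)(C)C)C[C@@H](OC(=O)CC(C)C)[C@]3(CO3)[C@@H]1CCC=C2C | intermediate
19 | ring B enone: C2(CH3)=C7–C8=O | C[C@]12[C@@H](O[Si](C)(C)C(C)(C)C)C[C@@H](OC(=O)CC(C)C)[C@]3(CO3)[C@@H]1CC(=O)C=C2C | intermediate
20 | sodium 8-olate of the 2(7),8-diene (not isolated) | C[C@]12[C@@H](O[Si](C)(C)C(C)(C)C)C[C@@H](OC(=O)CC(C)C)[C@]3(CO3)[C@@H]1C=C(O[Na])C=C2C | intermediate
21 | 9α-hydroxy enone (hydroxyl equatorial, cis to H10) | C[C@]12[C@@H](O[Si](C)(C)C(C)(C)C)C[C@@H](OC(=O)CC(C)C)[C@]3(CO3)[C@@H]1[C@@H](O)C(=O)C=C2C | intermediate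
22 | N-methoxy-N-methylpropanamide | CCC(=O)N(C)OC | starting material
23 | lithium (Z)-enolate of 22 (not isolated) | C/C=C(\O[Li])N(C)OC | intermediate
24 | aldol adduct: 8α-OH (axial), C17 side chain β (equatorial), 9α-OH, C17 as in target | C[C@]12[C@@H](O[Si](C)(C)C(C)(C)C)C[C@@H](OC(=O)CC(C)C)[C@]3(CO3)[C@@H]1[C@@H](O)[C@](O)([C@@H](C)C(=O)N(C)OC)C=C2C | intermediate
25 | 8α-hydroxy-9-ketone | C[C@]12[C@@H](O[Si](C)(C)C(C)(C)C)C[C@@H](OC(=O)CC(C)C)[C@]3(CO3)[C@@H]1C(=O)[C@](O)([C@@H](C)C(=O)N(C)OC)C=C2C | intermediate
26 | 14α-hydroxy 8α-hydroxy-9-ketone | C[C@]12[C@@H](O)C[C@@H](OC(=O)CC(C)C)[C@]3(CO3)[C@@H]1C(=O)[C@](O)([C@@H](C)C(=O)N(C)OC)C=C2C | intermediate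
27 | 8α,9β,14α-triol (8,9-trans-diaxial) | C[C@]12[C@@H](O)C[C@@H](OC(=O)CC(C)C)[C@]3(CO3)[C@@H]1[C@H](O)[C@](O)([C@@H](C)C(=O)N(C)OC)C=C2C | intermediate
28 | 9β,14α-diacetate with free 8α-OH | C[C@]12[C@@H](OC(C)=O)C[C@@H](OC(=O)CC(C)C)[C@]3(CO3)[C@@H]1[C@H](OC(C)=O)[C@](O)([C@@H](C)C(=O)N(C)OC)C=C2C | intermediate
29 | 8α-triethylsilyl ether of 28 | C[C@]12[C@@H](OC(C)=O)C[C@@H](OC(=O)CC(C)C)[C@]3(CO3)[C@@H]1[C@H](OC(C)=O)[C@](O[Si](CC)(CC)CC)([C@@H](C)C(=O)N(C)OC)C=C2C | intermediate
30 | seco compound: ring A with C1 acetyl (C2, C3) and C10 chain C9(OAc)–C8(OTES)(CHO)–C17H(CH3)–C19 amide | CC(=O)[C@@]1(C)[C@@H](OC(C)=O)C[C@@H](OC(=O)CC(C)C)[C@]2(CO2)[C@@H]1[C@H](OC(C)=O)[C@@](O[Si](CC)(CC)CC)(C=O)[C@@H](C)C(=O)N(C)OC | intermediate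
31 | [2-(chloromethyl)allyl]trimethylsilane | C=C(CCl)C[Si](C)(C)C | starting material
32 | 1-chloro-2-(trimethylsilylmethyl)allyllithium (not isolated) | [Li]C(Cl)C(=C)C[Si](C)(C)C | intermediate
33 | 3,3-dichloro-2-(trimethylsilylmethyl)prop-1-ene | ClC(Cl)C(=C)C[Si](C)(C)C | intermediate
34 | (E)-3-chloro-2-(trimethylsilylmethyl)allylchromium dichloride (not isolated) | Cl/C=C(/C[Cr](Cl)Cl)C[Si](C)(C)C | intermediate
35 | anti-(6S,7R)-chlorohydrin amide (not isolated) | CC(=O)[C@@]1(C)[C@@H](OC(C)=O)C[C@@H](OC(=O)CC(C)C)[C@]2(CO2)[C@@H]1[C@H](OC(C)=O)[C@@](O[Si](CC)(CC)CC)([C@@H](O)[C@@H](Cl)C(=C)C[Si](C)(C)C)[C@@H](C)C(=O)N(C)OC | intermediate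
36 | γ-lactone (O7–C19) with C2 methyl ketone, C6 chloride and C16 allylsilane | CC(=O)[C@@]1(C)[C@@H](OC(C)=O)C[C@@H](OC(=O)CC(C)C)[C@]2(CO2)[C@@H]1[C@H](OC(C)=O)[C@]3(O[Si](CC)(CC)CC)[C@@H](C)C(=O)O[C@H]3[C@@H](Cl)C(=C)C[Si](C)(C)C | intermediate
37 | potassium enolate of 36 at C2/C3 (not isolated) | C=C(O[K])[C@@]1(C)[C@@H](OC(C)=O)C[C@@H](OC(=O)CC(C)C)[C@]2(CO2)[C@@H]1[C@H](OC(C)=O)[C@]3(O[Si](CC)(CC)CC)[C@@H](C)C(=O)O[C@H]3[C@@H](Cl)C(=C)C[Si](C)(C)C | intermediate
38 | seco C2 methyl enol ether with C16 allylsilane (precursor of the key step) | C=C(C[Si](C)(C)C)[C@H](Cl)[C@@H]4OC(=O)[C@H](C)[C@@]4(O[Si](CC)(CC)CC)[C@@H](OC(C)=O)[C@H]2[C@@]3(CO3)[C@H](OC(=O)CC(C)C)C[C@H](OC(C)=O)[C@]2(C)C(OC)=C | intermediate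
39 | ten-membered C2 dimethyl ketal with C5=C16 (product of the key step) | C=C1CCC(OC)(OC)[C@@]2(C)[C@@H](OC(C)=O)C[C@@H](OC(=O)CC(C)C)[C@]3(CO3)[C@@H]2[C@H](OC(C)=O)[C@]4(O[Si](CC)(CC)CC)[C@@H](C)C(=O)O[C@H]4[C@H]1Cl | intermediate
40 | ten-membered C2 ketone | C=C1CCC(=O)[C@@]2(C)[C@@H](OC(C)=O)C[C@@H](OC(=O)CC(C)C)[C@]3(CO3)[C@@H]2[C@H](OC(C)=O)[C@]4(O[Si](CC)(CC)CC)[C@@H](C)C(=O)O[C@H]4[C@H]1Cl | intermediate
41 | (2S)-alcohol, hydroxyl on the C15 side | C=C1CC[C@H](O)[C@@]2(C)[C@@H](OC(C)=O)C[C@@H](OC(=O)CC(C)C)[C@]3(CO3)[C@@H]2[C@H](OC(C)=O)[C@]4(O[Si](CC)(CC)CC)[C@@H](C)C(=O)O[C@H]4[C@H]1Cl | intermediate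
42 | 2-isobutyrate, 8-O-triethylsilyl ether | C=C1CC[C@H](OC(=O)C(C)C)[C@@]2(C)[C@@H](OC(C)=O)C[C@@H](OC(=O)CC(C)C)[C@]3(CO3)[C@@H]2[C@H](OC(C)=O)[C@]4(O[Si](CC)(CC)CC)[C@@H](C)C(=O)O[C@H]4[C@H]1Cl | intermediate
43 | CNP0194902.1 | C=C1CC[C@H](OC(=O)C(C)C)[C@@]2(C)[C@@H](OC(C)=O)C[C@@H](OC(=O)CC(C)C)[C@]3(CO3)[C@@H]2[C@H](OC(C)=O)[C@]2(O)[C@@H](C)C(=O)O[C@H]2[C@H]1Cl | target

## Step count and least certain steps

Total step count: 27. Longest linear sequence: 26 steps (steps 1 to 19 and 21 to 27); step 20 prepares the allyl reagent.

Step 23 (key step). The most likely failure is capture of the enol ether radical cation by methanol, or intermolecular coupling, before the two termini meet, because a ten-membered closure is slow and the allylsilane is deactivated by the neighbouring chloride. Fallback with known chemistry: it sets out from 36. Bromodesilylation of the allylsilane with N-bromosuccinimide, with allylic transposition, should give the 2-(bromomethyl)allyl chloride F1. Slow addition of F1 to KN(SiMe3)2 in THF at high dilution should close the ring by intramolecular alkylation of the methyl ketone enolate (C3) at the primary allylic bromide (C4). This comes back to the route at 40, so 38 and 39 are bypassed.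

Step 22. The risks are C-methylation instead of O-methylation, competing enolisation of an acetate with Claisen-type acyl transfer, and deprotonation at C17 followed by β-elimination of the silyloxy group. Fallback: from 36, ketalisation under aprotic conditions (MeOSiMe3, catalytic Me3SiOTf, CH2Cl2, −78 °C) to the dimethyl ketal F2. Elimination of methanol with Me3SiOTf and i-Pr2NEt at low temperature then gives 38; the silyl triflate must be kept cold and short-lived because of the epoxide.

Step 21. The risks are poor facial selectivity at the hindered, α-quaternary aldehyde, erosion of the anti relationship, and further reduction of the product chloride by excess divalent chromium. Fallback: from 31 and 30. 31 is converted with Me2S and AgBF4 into the allyl sulfonium salt F3. Its ylide adds to 30 (Corey–Chaykovsky reaction) to give the trans vinyl epoxide F4. F4 is opened by chloride at the allylic carbon C6 with inversion (Li2CuCl4, THF, 0 °C), which makes use of the higher reactivity of the vinyl epoxide over the hindered spiro-epoxide. This gives 35, and acid-catalysed lactonisation as in step 21 returns to 36.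

Step 13. The risks are addition to the α face of the enone, giving the C8 epimer, and retro-aldol on warming. Fallback: from 19. α′-Enolisation and triflation (NaN(SiMe3)2, PhNTf2) should give the dienyl triflate F5. Negishi coupling with the zinc enolate BrZnCH(CH3)C(=O)N(OCH3)CH3 under Pd(PPh3)4 catalysis gives the diene amide F6, together with its C17 epimer, which is recycled by deprotonation and reprotonation. Dihydroxylation (OsO4, N-methylmorpholine N-oxide) of the C8=C9 bond from the α face, away from C15, returns to 24; here C8 is set by alkene oxidation instead of carbonyl addition.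

Step 25. The risk is poor or reversed facial selectivity of hydride addition to the C2 ketone, because the conformation of the ten-membered ring is not known in advance. Fallback: if the C2-epimeric alcohol F7 predominates, it is esterified with isobutyric acid under Mitsunobu conditions (PPh3, diisopropyl azodicarboxylate), which inverts C2 and comes back to the route at 42.

## Further compounds

F1 | step 23 | allylic bromide from 36 (CH2Br on C5, C5=C16, C6 chloride retained) | CC(=O)[C@@]1(C)[C@@H](OC(C)=O)C[C@@H](OC(=O)CC(C)C)[C@]2(CO2)[C@@H]1[C@H](OC(C)=O)[C@]3(O[Si](CC)(CC)CC)[C@@H](C)C(=O)O[C@H]3[C@@H](Cl)C(=C)CBr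
F2 | step 22 | C2 dimethyl ketal of 36 | COC(C)(OC)[C@@]1(C)[C@@H](OC(C)=O)C[C@@H](OC(=O)CC(C)C)[C@]2(CO2)[C@@H]1[C@H](OC(C)=O)[C@]3(O[Si](CC)(CC)CC)[C@@H](C)C(=O)O[C@H]3[C@@H](Cl)C(=C)C[Si](C)(C)C
F3 | step 21 | dimethyl[2-(trimethylsilylmethyl)allyl]sulfonium tetrafluoroborate | C=C(C[S+](C)C)C[Si](C)(C)C.F[B-](F)(F)F
F4 | step 21 | trans C6–C7 vinyl epoxide of the seco amide | CC(=O)[C@@]1(C)[C@@H](OC(C)=O)C[C@@H](OC(=O)CC(C)C)[C@]2(CO2)[C@@H]1[C@H](OC(C)=O)[C@@](O[Si](CC)(CC)CC)([C@H]3O[C@@H]3C(=C)C[Si](C)(C)C)[C@@H](C)C(=O)N(C)OC
F5 | step 13 | 8-trifluoromethanesulfonyloxy 2(7),8-diene | C[C@]12[C@@H](O[Si](C)(C)C(C)(C)C)C[C@@H](OC(=O)CC(C)C)[C@]3(CO3)[C@@H]1C=C(OS(=O)(=O)C(F)(F)F)C=C2C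
F6 | step 13 | 2(7),8-diene carrying the C17–C19 amide on C8 | C[C@]12[C@@H](O[Si](C)(C)C(C)(C)C)C[C@@H](OC(=O)CC(C)C)[C@]3(CO3)[C@@H]1C=C([C@@H](C)C(=O)N(C)OC)C=C2C
F7 | step 25 | C2 epimer of 41 | C=C1CC[C@@H](O)[C@@]2(C)[C@@H](OC(C)=O)C[C@@H](OC(=O)CC(C)C)[C@]3(CO3)[C@@H]2[C@H](OC(C)=O)[C@]4(O[Si](CC)(CC)CC)[C@@H](C)C(=O)O[C@H]4[C@H]1Cl
A1 | alternative 1 | ring A cycloadduct with C2 aldehyde, C14 benzyl ether, C12 silyl enol ether and C8–C9 dioxolane | O=C[C@@]2(C)[C@@H](OCc4ccccc4)C=C(O[Si](C)(C)C(C)(C)C)[C@@H](C)[C@@H]2[C@H]5COC(C)(C)O5
A2 | alternative 2 | bicyclic C2,C14-dione with C11 formyl group and (Z)-C5=C6 alkene | C1/C(C)=C\[C@@H]2OC(=O)[C@H](C)[C@@]2(O[Si](C)(C)C)[C@@H](OC(C)=O)[C@H]3[C@H](C=O)[C@H](O[Si](C)(C)C(C)(C)C)CC(=O)[C@]3(C)C(=O)C1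
A3 | alternative 3 | ten-membered C2 ketone with C16=C5–C6=C7 diene | C1CC(=O)[C@@]2(C)[C@@H](O[Si](C)(C)C(C)(C)C)C[C@@H](O[Si](C)(C)C(C)(C)C)[C@]3(CO3)[C@@H]2[C@H](O[Si](C)(C)C(C)(C)C)[C@](O[Si](CC)(CC)CC)([C@@H](C)COCc4ccc(OC)cc4)/C=C/C1=C
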